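**Retrosynthetic overview**

- The last skeletal bond made is C4–C4a. It closes the pyran (ring B: O2, C1, C8a, C4a, C4, C3) onto a finished, fully substituted cyclohexenone (ring A); only a double desilylation follows.
- Enabling feature: in ring B, O2 lies between the allylic C1 (C1–C8a=C4a) and the vinylic C3 (C3=C4). The open form is therefore an allyl vinyl ether whose termini C4 and C4a are the atoms to be joined. A phenylthio group on C4a lets the Claisen product lose PhSH to a 1-oxatriene (O=C3–C4=C4a–C8a=C1), which re-forms O2–C1 by oxa-6π closure.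
- The allyl vinyl ether comes from the ring A enone by Morita–Baylis–Hillman hydroxymethylation (C1), ketal exchange with the dimethyl ketal of (E)-pent-3-en-2-one (O2–C3, C4, propenyl) and thiol addition/oxidation (C4a–S).
- Ring A is bought as 2-methylcyclohexane-1,3-dione. Its enol ester with the protected aryl acid is reduced (CBS, sets C6) and epoxidised; a 1,2-acyloxy shift then sets C7 and moves the hindered ester from O8 to O7. Saegusa oxidation gives the enone.
- Ring order: aryl ring and ring A are bought, ring B is formed last; the aryl acid is made from orcinaldehyde.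

Key step: step 13

Remark: isochromene numbering of the target (C1, O2, C3, C4, C4a, C5–C8, C8a) is used for all ring atoms; the target is read as (6R,7S), that is, 6-OH trans to the 7-acyloxy group; "aroate" below means 2-methoxy-6-methyl-4-(triisopropylsilyloxy)benzoate.

**Route**

Step 1
Reactants: 1 2,4-dihydroxy-6-methylbenzaldehyde
Product: 2 2-hydroxy-6-methyl-4-(triisopropylsilyloxy)benzaldehyde
Conditions: TIPSCl, imidazole, CH2Cl2, 0 to 23 °C
Reagents that add atoms: triisopropylsilyl chloride, CC(C)[Si](Cl)(C(C)C)C(C)C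
Why: Selective O-silylation of the para-hydroxyl should occur because the ortho-hydroxyl is hydrogen-bonded to the aldehyde and shielded by it.

Step 2
Reactants: 2 2-hydroxy-6-methyl-4-(triisopropylsilyloxy)benzaldehyde
Product: 3 2-methoxy-6-methyl-4-(triisopropylsilyloxy)benzaldehyde
Conditions: MeI, K2CO3, acetone, 23 °C
Reagents that add atoms: iodomethane, CI
Why: Williamson O-methylation of the remaining phenol; the bulky aryl triisopropylsilyl ether should tolerate carbonate at room temperature.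

Step 3
Reactants: 3 2-methoxy-6-methyl-4-(triisopropylsilyloxy)benzaldehyde
Product: 4 2-methoxy-6-methyl-4-(triisopropylsilyloxy)benzoic acid
Conditions: NaClO2, NaH2PO4, 2-methyl-2-butene, t-BuOH/H2O, 23 °C
Reagents that add atoms: sodium chlorite, [Na+].[O-]Cl=O
Why: Pinnick oxidation should convert the electron-rich, di-ortho-substituted aldehyde to the acid at about pH 4 without touching the silyl ether, the alkene scavenging HOCl so that the ring is not chlorinated.

Step 4
Reactants: 4 2-methoxy-6-methyl-4-(triisopropylsilyloxy)benzoic acid, 5 2-methylcyclohexane-1,3-dione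
Product: 7 2-methyl-3-oxocyclohex-1-en-1-yl aroate, via acid chloride 6 (not isolated)
Conditions: (COCl)2, DMF (cat.), CH2Cl2, 0 to 23 °C, evaporate; then 5, Et3N, CH2Cl2, 0 °C
Reagents that add atoms: none
Why: Enol ester formation by O-acylation of the dione enolate; the di-ortho-substituted aroyl chloride should react at oxygen, and no acyl-transfer catalyst is present that could move the acyl group to carbon.

Step 5
Reactants: 7 2-methyl-3-oxocyclohex-1-en-1-yl aroate
Product: 8 (3R)-3-hydroxy-2-methylcyclohex-1-en-1-yl aroate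
Conditions: (S)-2-methyl-CBS-oxazaborolidine (20 mol%), catecholborane, toluene, −78 to −40 °C
Reagents that add atoms: none
Why: Corey–Bakshi–Shibata 1,2-reduction in which the alpha-methylated alkenyl side acts as the large group, so the (S)-catalyst (the one that gives (R)-1-phenylethanol) should give the (3R)-alcohol, which becomes C6 of the target.

Step 6
Reactants: 8 (3R)-3-hydroxy-2-methylcyclohex-1-en-1-yl aroate
Product: 10 (1S,2R)-2-hydroxy-1-methyl-6-oxocyclohexyl aroate, via epoxide 9 (not isolated)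
Conditions: mCPBA, CH2Cl2, 0 °C; then toluene, 80 °C
Reagents that add atoms: meta-chloroperbenzoic acid, OOC(=O)c1cccc(Cl)c1
Why: Henbest hydroxyl-directed epoxidation should place the epoxide oxygen cis to the hydroxyl, and the thermal 1,2-acyloxy shift of the enol ester epoxide (ester carbonyl oxygen opens the methyl-bearing carbon from the back, with inversion) should then put the aroyloxy group trans to the hydroxyl, setting C7 (S) and making the hindered tertiary ester intramolecularly.

Step 7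
Reactants: 10 (1S,2R)-2-hydroxy-1-methyl-6-oxocyclohexyl aroate
Product: 11 (1S,2R)-2-(tert-butyldimethylsilyloxy)-1-methyl-6-oxocyclohexyl aroate
Conditions: TBSOTf, 2,6-lutidine, CH2Cl2, −78 to 0 °C
Reagents that add atoms: tert-butyldimethylsilyl triflate, CC(C)(C)[Si](C)(C)OS(=O)(=O)C(F)(F)F
Why: Silylation of the hindered secondary alcohol with the silyl triflate and a non-nucleophilic base, under which the di-ortho-substituted ester should not migrate.

Step 8
Reactants: 11 (1S,2R)-2-(tert-butyldimethylsilyloxy)-1-methyl-6-oxocyclohexyl aroate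
Product: 13 (1S,6R)-6-(tert-butyldimethylsilyloxy)-1-methyl-2-oxocyclohex-3-en-1-yl aroate, via silyl enol ether 12 (not isolated)
Conditions: LiN(SiMe3)2, TMSCl, THF, −78 °C; then Pd(OAc)2, MeCN, 23 °C
Reagents that add atoms: none
Why: Saegusa–Ito dehydrogenation; the ketone has alpha-hydrogens only on its CH2 side, so a single silyl enol ether should form and Pd(OAc)2 should turn it into the C8a=C4a enone.

Step 9
Reactants: 13 (1S,6R)-6-(tert-butyldimethylsilyloxy)-1-methyl-2-oxocyclohex-3-en-1-yl aroate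
Product: 14 (1S,6R)-6-(tert-butyldimethylsilyloxy)-3-(hydroxymethyl)-1-methyl-2-oxocyclohex-3-en-1-yl aroate
Conditions: aqueous HCHO, DMAP (20 mol%), THF/H2O, 23 °C
Reagents that add atoms: formaldehyde, C=O
Why: Morita–Baylis–Hillman hydroxymethylation of the cyclohexenone at C8a under nucleophilic amine catalysis, which introduces C1.

Step 10
Reactants: 15 (E)-pent-3-en-2-one
Product: 16 (E)-4,4-dimethoxypent-2-ene
Conditions: MeOSiMe3 (2.2 equiv), TMSOTf (1 mol%), CH2Cl2, −78 °C; pyridine quench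
Reagents that add atoms: methoxytrimethylsilane, CO[Si](C)(C)C
Why: Noyori acetalisation with an alkoxysilane should give the dimethyl ketal of the enone without conjugate addition of methanol or shift of the double bond.

Step 11
Reactants: 14 (1S,6R)-6-(tert-butyldimethylsilyloxy)-3-(hydroxymethyl)-1-methyl-2-oxocyclohex-3-en-1-yl aroate, 16 (E)-4,4-dimethoxypent-2-ene
Product: 17 (1S,6R)-6-(tert-butyldimethylsilyloxy)-3-{[(E)-2-methoxypent-3-en-2-yl]oxymethyl}-1-methyl-2-oxocyclohex-3-en-1-yl aroate (both ketal epimers)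
Conditions: 16 (3 equiv), PPTS (2 mol%), 5 Å molecular sieves, CH2Cl2, 0 to 23 °C
Reagents that add atoms: none
Why: Acid-catalysed transketalisation of the primary allylic alcohol through the allyl-stabilised methoxy oxocarbenium ion, driven by excess ketal and uptake of MeOH; it forms the O2–C3 bond.

Step 12
Reactants: 17 (1S,6R)-6-(tert-butyldimethylsilyloxy)-3-{[(E)-2-methoxypent-3-en-2-yl]oxymethyl}-1-methyl-2-oxocyclohex-3-en-1-yl aroate
Product: 20 (1S,6R)-6-(tert-butyldimethylsilyloxy)-3-{[(E)-2-methoxypent-3-en-2-yl]oxymethyl}-1-methyl-2-oxo-4-(phenylsulfanyl)cyclohex-3-en-1-yl aroate, via beta-thio ketone 18 (not isolated), via alpha-chloro sulfide 19 (not isolated)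
Conditions: PhSH (1.0 equiv), Et3N (5 mol%), CH2Cl2, 0 °C; then NCS, −20 °C; then Et3N (1.5 equiv), −20 to 23 °C
Reagents that add atoms: thiophenol, Sc1ccccc1
Why: Thia-Michael addition followed by NCS chlorination of the sulfide (Pummerer-type alpha-chlorination) and dehydrochlorination towards the acidic C8a should give the beta-phenylthio enone; the hydroxyl is already masked as the ketal, so no alkoxysulfonium (Corey–Kim) pathway is open.

Step 13
Reactants: 20 (1S,6R)-6-(tert-butyldimethylsilyloxy)-3-{[(E)-2-methoxypent-3-en-2-yl]oxymethyl}-1-methyl-2-oxo-4-(phenylsulfanyl)cyclohex-3-en-1-yl aroate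
Product: 24 (6R,7S)-6-(tert-butyldimethylsilyloxy)-7-methyl-8-oxo-3-[(E)-prop-1-enyl]-5,6,7,8-tetrahydro-1H-isochromen-7-yl aroate, via enol ether 21 (not isolated), via Claisen ketone 22 (not isolated), via oxatriene 23 (not isolated)
Conditions: 2,4-dinitrophenol (5 mol%), toluene, 110 °C with removal of MeOH; then DBU (1.2 equiv), 0 to 23 °C
Reagents that add atoms: none
Why: Proposed new method: acid-catalysed loss of MeOH from the mixed ketal should give allyl vinyl ether 21, whose Claisen [3,3] shift (chair transition state) joins C4 to C4a and opens O2–C1; E1cB loss of thiophenol from beta-thio ketone 22 then gives (Z)-1-oxatriene 23, and its oxa-6π electrocyclisation re-forms O2–C1, so that the only new skeletal bond between 20 and 24 is C4–C4a. The closest known reaction types are the ketal Claisen rearrangement of allylic alcohols with 2-alkoxydienes (Johnson and Saucy–Marbet variants), Claisen rearrangements of Morita–Baylis–Hillman-type allyl systems, and the Knoevenagel or propargyl-Claisen/oxa-6π routes to 2H-pyrans; what is new is the leaving group on the allyl terminus that turns the Claisen product into the oxatriene. Ring B is closed in a net 6-endo sense (vinyl terminus C4 onto C4a of the enone whose alpha-carbon C8a carries the tether) and is sealed by a thermally allowed disrotatory 6π closure between the C3 carbonyl oxygen and the exocyclic C1 methylene. No stereocentre of 24 is made here: the quaternary C4a of 22 is transient, and C6 and C7 cannot epimerise because C7 is fully substituted and C6 is not alpha to a carbonyl. The step needs the [3,3] shift to outrun heterolysis of the allylic C1–O2 bond and reaction through the isomeric enol ether; only a weak acid and heat are used, the sulfur donor on C4a and the acyl group on C8a both accelerate the Claisen shift, and the unsubstituted C4 methylene is the faster terminus under Curtin–Hammett conditions. Elimination before or after O–C1 bond formation, and E/Z isomerisation of 23 by reversible thiolate addition, all lead to 24, whose push-pull dienone is the thermodynamic sink.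

Step 14
Reactants: 24 (6R,7S)-6-(tert-butyldimethylsilyloxy)-7-methyl-8-oxo-3-[(E)-prop-1-enyl]-5,6,7,8-tetrahydro-1H-isochromen-7-yl aroate
Product: 25 (6R,7S)-6-hydroxy-7-methyl-8-oxo-3-[(E)-prop-1-enyl]-5,6,7,8-tetrahydro-1H-isochromen-7-yl 4-hydroxy-2-methoxy-6-methylbenzoate
Conditions: HF·pyridine, pyridine, THF, 0 to 23 °C
Reagents that add atoms: none
Why: Fluoride-mediated cleavage of both silyl ethers under buffered, non-basic conditions, which should avoid retro-aldol cleavage and acyl migration in the beta-hydroxy ketone and spare the vinylogous-ester-like dienol ether.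

**Compound list**

1 | 2,4-dihydroxy-6-methylbenzaldehyde (orcinaldehyde) | Cc1cc(O)cc(O)c1C=O | starting material
2 | 2-hydroxy-6-methyl-4-(triisopropylsilyloxy)benzaldehyde | Cc1cc(O[Si](C(C)C)(C(C)C)C(C)C)cc(O)c1C=O | intermediate
3 | 2-methoxy-6-methyl-4-(triisopropylsilyloxy)benzaldehyde | COc1cc(O[Si](C(C)C)(C(C)C)C(C)C)cc(C)c1C=O | intermediate
4 | 2-methoxy-6-methyl-4-(triisopropylsilyloxy)benzoic acid | COc1cc(O[Si](C(C)C)(C(C)C)C(C)C)cc(C)c1C(=O)O | intermediate
5 | 2-methylcyclohexane-1,3-dione | CC1C(=O)CCCC1=O | starting material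
6 | 2-methoxy-6-methyl-4-(triisopropylsilyloxy)benzoyl chloride | COc1cc(O[Si](C(C)C)(C(C)C)C(C)C)cc(C)c1C(Cl)=O | intermediate
7 | 2-methyl-3-oxocyclohex-1-en-1-yl 2-methoxy-6-methyl-4-(triisopropylsilyloxy)benzoate | CC1=C(OC(=O)c2c(C)cc(O[Si](C(C)C)(C(C)C)C(C)C)cc2OC)CCCC1=O | intermediate
8 | (3R)-3-hydroxy-2-methylcyclohex-1-en-1-yl 2-methoxy-6-methyl-4-(triisopropylsilyloxy)benzoate | CC1=C(OC(=O)c2c(C)cc(O[Si](C(C)C)(C(C)C)C(C)C)cc2OC)CCC[C@H]1O | intermediate
9 | (1R,2R,6R)-2-hydroxy-1-methyl-7-oxabicyclo[4.1.0]heptan-6-yl 2-methoxy-6-methyl-4-(triisopropylsilyloxy)benzoate (epoxide oxygen cis to the hydroxyl) | C[C@]12O[C@@]1(OC(=O)c3c(C)cc(O[Si](C(C)C)(C(C)C)C(C)C)cc3OC)CCC[C@H]2O | intermediate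
10 | (1S,2R)-2-hydroxy-1-methyl-6-oxocyclohexyl 2-methoxy-6-methyl-4-(triisopropylsilyloxy)benzoate | O=C1[C@@](C)(OC(=O)c2c(C)cc(O[Si](C(C)C)(C(C)C)C(C)C)cc2OC)[C@H](O)CCC1 | intermediate
11 | (1S,2R)-2-(tert-butyldimethylsilyloxy)-1-methyl-6-oxocyclohexyl 2-methoxy-6-methyl-4-(triisopropylsilyloxy)benzoate | O=C1[C@@](C)(OC(=O)c2c(C)cc(O[Si](C(C)C)(C(C)C)C(C)C)cc2OC)[C@H](O[Si](C)(C)C(C)(C)C)CCC1 | intermediate
12 | (1S,6R)-6-(tert-butyldimethylsilyloxy)-1-methyl-2-(trimethylsilyloxy)cyclohex-2-en-1-yl 2-methoxy-6-methyl-4-(triisopropylsilyloxy)benzoate | C[Si](C)(C)OC1=CCC[C@@H](O[Si](C)(C)C(C)(C)C)[C@]1(C)OC(=O)c2c(C)cc(O[Si](C(C)C)(C(C)C)C(C)C)cc2OC | intermediate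
13 | (1S,6R)-6-(tert-butyldimethylsilyloxy)-1-methyl-2-oxocyclohex-3-en-1-yl 2-methoxy-6-methyl-4-(triisopropylsilyloxy)benzoate | O=C1[C@@](C)(OC(=O)c2c(C)cc(O[Si](C(C)C)(C(C)C)C(C)C)cc2OC)[C@H](O[Si](C)(C)C(C)(C)C)CC=C1 | intermediate
14 | (1S,6R)-6-(tert-butyldimethylsilyloxy)-3-(hydroxymethyl)-1-methyl-2-oxocyclohex-3-en-1-yl 2-methoxy-6-methyl-4-(triisopropylsilyloxy)benzoate | O=C1[C@@](C)(OC(=O)c2c(C)cc(O[Si](C(C)C)(C(C)C)C(C)C)cc2OC)[C@H](O[Si](C)(C)C(C)(C)C)CC=C1CO | intermediate
15 | (E)-pent-3-en-2-one | C/C=C/C(C)=O | starting material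
16 | (E)-4,4-dimethoxypent-2-ene | C/C=C/C(C)(OC)OC | intermediate
17 | (1S,6R)-6-(tert-butyldimethylsilyloxy)-3-{[(E)-2-methoxypent-3-en-2-yl]oxymethyl}-1-methyl-2-oxocyclohex-3-en-1-yl 2-methoxy-6-methyl-4-(triisopropylsilyloxy)benzoate (both ketal epimers) | O=C1[C@@](C)(OC(=O)c2c(C)cc(O[Si](C(C)C)(C(C)C)C(C)C)cc2OC)[C@H](O[Si](C)(C)C(C)(C)C)CC=C1COC(C)(OC)/C=C/C | intermediate
18 | (1S,6R)-6-(tert-butyldimethylsilyloxy)-3-{[(E)-2-methoxypent-3-en-2-yl]oxymethyl}-1-methyl-2-oxo-4-(phenylsulfanyl)cyclohexyl 2-methoxy-6-methyl-4-(triisopropylsilyloxy)benzoate (mixture at C3 and C4) | O=C1[C@@](C)(OC(=O)c2c(C)cc(O[Si](C(C)C)(C(C)C)C(C)C)cc2OC)[C@H](O[Si](C)(C)C(C)(C)C)CC(Sc3ccccc3)C1COC(C)(OC)/C=C/C | intermediate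
19 | (1S,6R)-6-(tert-butyldimethylsilyloxy)-4-chloro-3-{[(E)-2-methoxypent-3-en-2-yl]oxymethyl}-1-methyl-2-oxo-4-(phenylsulfanyl)cyclohexyl 2-methoxy-6-methyl-4-(triisopropylsilyloxy)benzoate (mixture at C3 and C4) | O=C1[C@@](C)(OC(=O)c2c(C)cc(O[Si](C(C)C)(C(C)C)C(C)C)cc2OC)[C@H](O[Si](C)(C)C(C)(C)C)CC(Cl)(Sc3ccccc3)C1COC(C)(OC)/C=C/C | intermediate
20 | (1S,6R)-6-(tert-butyldimethylsilyloxy)-3-{[(E)-2-methoxypent-3-en-2-yl]oxymethyl}-1-methyl-2-oxo-4-(phenylsulfanyl)cyclohex-3-en-1-yl 2-methoxy-6-methyl-4-(triisopropylsilyloxy)benzoate | O=C1[C@@](C)(OC(=O)c2c(C)cc(O[Si](C(C)C)(C(C)C)C(C)C)cc2OC)[C@H](O[Si](C)(C)C(C)(C)C)CC(Sc3ccccc3)=C1COC(C)(OC)/C=C/C | intermediate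
21 | (1S,6R)-6-(tert-butyldimethylsilyloxy)-1-methyl-2-oxo-3-{[(E)-penta-1,3-dien-2-yl]oxymethyl}-4-(phenylsulfanyl)cyclohex-3-en-1-yl 2-methoxy-6-methyl-4-(triisopropylsilyloxy)benzoate | O=C1[C@@](C)(OC(=O)c2c(C)cc(O[Si](C(C)C)(C(C)C)C(C)C)cc2OC)[C@H](O[Si](C)(C)C(C)(C)C)CC(Sc3ccccc3)=C1COC(=C)/C=C/C | intermediate
22 | (1S,6R)-6-(tert-butyldimethylsilyloxy)-1-methyl-3-methylidene-2-oxo-4-[(E)-2-oxopent-3-enyl]-4-(phenylsulfanyl)cyclohexyl 2-methoxy-6-methyl-4-(triisopropylsilyloxy)benzoate (both C4 epimers) | O=C1[C@@](C)(OC(=O)c2c(C)cc(O[Si](C(C)C)(C(C)C)C(C)C)cc2OC)[C@H](O[Si](C)(C)C(C)(C)C)CC(Sc3ccccc3)(CC(=O)/C=C/C)C1=C | intermediate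
23 | (1S,4Z,6R)-6-(tert-butyldimethylsilyloxy)-1-methyl-3-methylidene-2-oxo-4-[(E)-2-oxopent-3-enylidene]cyclohexyl 2-methoxy-6-methyl-4-(triisopropylsilyloxy)benzoate | O=C1[C@@](C)(OC(=O)c2c(C)cc(O[Si](C(C)C)(C(C)C)C(C)C)cc2OC)[C@H](O[Si](C)(C)C(C)(C)C)C/C(=C/C(=O)/C=C/C)C1=C | intermediate
24 | (6R,7S)-6-(tert-butyldimethylsilyloxy)-7-methyl-8-oxo-3-[(E)-prop-1-enyl]-5,6,7,8-tetrahydro-1H-isochromen-7-yl 2-methoxy-6-methyl-4-(triisopropylsilyloxy)benzoate | C/C=C/C1=CC2=C(CO1)C(=O)[C@@](C)(OC(=O)c1c(C)cc(O[Si](C(C)C)(C(C)C)C(C)C)cc1OC)[C@H](O[Si](C)(C)C(C)(C)C)C2 | intermediate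
25 | (6R,7S)-6-hydroxy-7-methyl-8-oxo-3-[(E)-prop-1-enyl]-5,6,7,8-tetrahydro-1H-isochromen-7-yl 4-hydroxy-2-methoxy-6-methylbenzoate | C/C=C/C1=CC2=C(CO1)C(=O)[C@@](C)(OC(=O)c1c(C)cc(O)cc1OC)[C@H](O)C2 | target

**Step count and risks**

Total step count: 14. Longest linear sequence: 13 (steps 1 to 9 and 11 to 14; step 10 is a one-step side branch).

Steps most likely to fail:

1. Step 13 (Proposed new method). The allylic C1–O2 bond may ionise (the cation is stabilised by the sulfur-substituted enone) and recombine at C1 in a formal [1,3] shift instead of the [3,3] shift; the ketal may lose the wrong alkoxy group; or the alpha-methylene ketone may oligomerise before the electrocyclisation. The fallback makes the C4–C4a bond by known polar chemistry. It sets out from 20 and returns at 24. Methanolysis of the ketal (PPTS, MeOH) would give (1S,6R)-6-(tert-butyldimethylsilyloxy)-3-(hydroxymethyl)-1-methyl-2-oxo-4-(phenylsulfanyl)cyclohex-3-en-1-yl 2-methoxy-6-methyl-4-(triisopropylsilyloxy)benzoate F1. The kinetic lithium enolate of 15 (LiN(iPr)2, THF, −78 °C, 2.2 equiv) would then displace thiophenolate from this vinylogous thioester by conjugate addition–elimination to give (1S,6R)-6-(tert-butyldimethylsilyloxy)-3-(hydroxymethyl)-1-methyl-2-oxo-4-[(E)-2-oxopent-3-enyl]cyclohex-3-en-1-yl 2-methoxy-6-methyl-4-(triisopropylsilyloxy)benzoate F2. PPTS with 4 Å molecular sieves in benzene at 50 °C should close the hemiketal between the C1 hydroxyl and the C3 ketone and dehydrate it to 24.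

2. Step 6. The acyloxy shift may take the retentive course (opening at the acyloxy-bearing carbon and acyl transfer to the epoxide oxygen), or the free hydroxyl may capture the acyl group, so that the aroyloxy group ends cis to the C6 oxygen or on the wrong oxygen. The fallback uses that retentive course from the opposite epoxide face. It sets out from 8 and returns at 11. Silylation first (TBSOTf, 2,6-lutidine) would give (3R)-3-(tert-butyldimethylsilyloxy)-2-methylcyclohex-1-en-1-yl 2-methoxy-6-methyl-4-(triisopropylsilyloxy)benzoate F3. Dimethyldioxirane (acetone, −20 °C) should then epoxidise anti to the bulky silyloxy group to give (1S,2R,6S)-2-(tert-butyldimethylsilyloxy)-1-methyl-7-oxabicyclo[4.1.0]heptan-6-yl 2-methoxy-6-methyl-4-(triisopropylsilyloxy)benzoate F4. Catalytic p-toluenesulfonic acid should pass the acyl group to the epoxide oxygen with retention at the methyl-bearing carbon, which gives 11 directly and makes step 7 unnecessary.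

3. Step 5. Hydride may add in the conjugate (1,4) sense with loss of the aroate, or face selectivity may be poor on a vinylogous-anhydride carbonyl. The fallback replaces catalyst control by enzymatic resolution. It sets out from 7 and returns at 8. Luche reduction (NaBH4, CeCl3, MeOH, −78 °C) would give racemic 3-hydroxy-2-methylcyclohex-1-en-1-yl 2-methoxy-6-methyl-4-(triisopropylsilyloxy)benzoate F5. Lipase-catalysed acylation (Candida antarctica lipase B, vinyl acetate) should convert the (R)-alcohol selectively into (3R)-3-acetoxy-2-methylcyclohex-1-en-1-yl 2-methoxy-6-methyl-4-(triisopropylsilyloxy)benzoate F6, which is separated from the unreacted (S)-alcohol. Mild methanolysis (K2CO3, MeOH, 0 °C), which the di-ortho-substituted enol aroate should resist, then gives 8.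

Further compounds
F1 | step 13 | (1S,6R)-6-(tert-butyldimethylsilyloxy)-3-(hydroxymethyl)-1-methyl-2-oxo-4-(phenylsulfanyl)cyclohex-3-en-1-yl 2-methoxy-6-methyl-4-(triisopropylsilyloxy)benzoate | O=C1[C@@](C)(OC(=O)c2c(C)cc(O[Si](C(C)C)(C(C)C)C(C)C)cc2OC)[C@H](O[Si](C)(C)C(C)(C)C)CC(Sc3ccccc3)=C1CO
F2 | step 13 | (1S,6R)-6-(tert-butyldimethylsilyloxy)-3-(hydroxymethyl)-1-methyl-2-oxo-4-[(E)-2-oxopent-3-enyl]cyclohex-3-en-1-yl 2-methoxy-6-methyl-4-(triisopropylsilyloxy)benzoate | O=C1[C@@](C)(OC(=O)c2c(C)cc(O[Si](C(C)C)(C(C)C)C(C)C)cc2OC)[C@H](O[Si](C)(C)C(C)(C)C)CC(CC(=O)/C=C/C)=C1CO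
F3 | step 6 | (3R)-3-(tert-butyldimethylsilyloxy)-2-methylcyclohex-1-en-1-yl 2-methoxy-6-methyl-4-(triisopropylsilyloxy)benzoate | CC1=C(OC(=O)c2c(C)cc(O[Si](C(C)C)(C(C)C)C(C)C)cc2OC)CCC[C@H]1O[Si](C)(C)C(C)(C)C
F4 | step 6 | (1S,2R,6S)-2-(tert-butyldimethylsilyloxy)-1-methyl-7-oxabicyclo[4.1.0]heptan-6-yl 2-methoxy-6-methyl-4-(triisopropylsilyloxy)benzoate (epoxide oxygen trans to the silyloxy group) | C[C@@]12O[C@]1(OC(=O)c3c(C)cc(O[Si](C(C)C)(C(C)C)C(C)C)cc3OC)CCC[C@H]2O[Si](C)(C)C(C)(C)C
F5 | step 5 | racemic 3-hydroxy-2-methylcyclohex-1-en-1-yl 2-methoxy-6-methyl-4-(triisopropylsilyloxy)benzoate | CC1=C(OC(=O)c2c(C)cc(O[Si](C(C)C)(C(C)C)C(C)C)cc2OC)CCCC1O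
F6 | step 5 | (3R)-3-acetoxy-2-methylcyclohex-1-en-1-yl 2-methoxy-6-methyl-4-(triisopropylsilyloxy)benzoate | CC1=C(OC(=O)c2c(C)cc(O[Si](C(C)C)(C(C)C)C(C)C)cc2OC)CCC[C@H]1OC(C)=O
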